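At the reading time of 5.0 h, south-west and north-west have received two portions of G, since their third falls later, at 6.00 h. A flask is therefore measured here by the G that L has been exposed to: the clock θ, each portion's concentration times the hours it has stood, summed.

| flask | L | G | remark | time |
|---|---|---|---|---|
| red | 0.033 M | 0.21 M (in portions, 3) | run made earlier; portions every 1.5 h |  |
| blue | 0.24 M | 0.21 M (in portions, 3) | run made earlier; portions every 1.5 h |  |
| violet | 0.14 M | 0.16 M (in portions, 3) | run made earlier; portions every 1.5 h |  |
| north | 0.14 M | 0.210 M (in portions, 3) | the portions of G follow each other after 1.5 h, the first at the start | 5.0 h |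
| south-west | 0.14 M | 0.0500 M (in portions, 3) | the portions of G follow each other after 3.0 h, the first at the start | 5.0 h |
| west | 0.040 M | 0.210 M (in portions, 3) | the portions of G follow each other after 1.5 h, the first at the start | 5.0 h |
| east | 0.30 M | 0.210 M (in portions, 3) | the portions of G follow each other after 1.5 h, the first at the start | 5.0 h |
| north-west | 0.040 M | 0.600 M (in portions, 3) | the portions of G follow each other after 3.0 h, the first at the start | 5.0 h |

| run | time / h | X / % | E / % | L / % |
|---|---|---|---|---|
| red | 1.33 | 1 | 2 | 93 |
| red | 2.50 | 3 | 2 | 80 |
| red | 4.00 | 15 | 7 | 58 |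
| red | 5.00 | 16 | 10 | 47 |
| blue | 0.417 | 0 | 0 | 95 |
| blue | 1.00 | 0 | 0 | 92 |
| blue | 2.00 | 2 | 2 | 87 |
| blue | 5.00 | 8 | 2 | 60 |
| violet | 0.417 | 1 | 0 | 99 |
| violet | 1.00 | 0 | 0 | 96 |
| violet | 2.00 | 1 | 0 | 88 |
| violet | 5.00 | 9 | 1 | 64 |

(scatter of a reading: 1.5 percentage points)

- ranking by share of X in all that became X or E, from high to low, at 5.0 h (north / south-west / west / east / north-west)
- the share of X in all that became X or E of the flask you put first, at 5.0 h
- the share of X in all that became X or E of the flask you put last, at 5.0 h

- percentages count the whole charge, also what has not yet gone in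

In red, L stands at 0.033 M against 0.21 M of G, so as an estimate G is counted as charged and L is taken as falling pseudo-first-order on this clock. By 5.00 h the red clock reads 0.735 M·h and L reads 47 %. That reading gives h = 0.675 M·h, the half-life dose, the exposure to G that halves L.

A flask has then run n = θ/h half-lives, and red stands at 1.09. Red's E over X, 10 to 16, gives the reading r = 0.574 per half-life. My own reckoning takes E/X as rn, so the share of X is one over one plus rn:

south-west: θ = 0.117 M·h, n = 0.173, share 91.0 %

north-west: θ = 1.40 M·h, n = 2.07, share 45.7 %

The weak link is θ, which counts G as charged although L consumes it. Blue, with the same G schedule as red, reads 60 % of L at 5.00 h, so its clock, read from L itself, is n = 0.737, worth a share of 70.3 %. East, charged with 0.30 M of L, should stand at or above that share. West, at 0.040 M of L, should stay near red, with north between west and east.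

The forecast gives south-west > east > north > west > north-west, with 93 % and 42 %, on the ground that “E appears to need a further G”. Its order is mine, but its top lies above mine and its low below.

The flasks give south-west > east > north > west > north-west, with 85.4 % first and 53.8 % last.

    L + G → D (k = 0.370 /M/h)
    D ⇌ J (K = 42.0, k = 0.0530 /h)
    L + G → Z (k = 0.730 /M/h)
    G + D → X (k = 12.0 /M/h)
    G + Z → E (k = 0.720 /M/h)

North-west has not come to rest at 5.0 h. Its 2.07 half-lives leave 23.7 % of L by reckoning, and the flask holds 24.4 %, with 29.4 % standing as Z. By 50.0 h L is at 0 % and Z at 0 %, while E has gone from 20.7 % to 66.4 % and X from 24.2 % to 33.1 %. E gains more than X, so the share of X falls from 53.8 % to 33.3 %.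

Read at 8.0 h, north-west has its third portion in, so θ = 3.00 M·h, n = 4.45, and L should stand at 4.58 %, with a share of 28.1 %. The computed flask holds 5.11 % of L, and its share is 40.8 %.

All runs are calculated with constants of no real substance, and the scatter is random.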